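**Plan**

1. Numbering: side-chain carbons C1' to C32' run from ring carbon C-3 of the naphthoquinone (quinoid ring B, benzo ring A). Retrosynthetic cuts, in order: ring B quinone back to its 1,4-dimethyl ether; C17'–C18' (an sp3 CH2 joined to the CH end of the E C18'=C19' olefin), which divides the molecule into a C19 alkenyl iodide and a C34 aryl pentaene; then C-3–C1', C16'=C17', C21'–C22', the C–CH3 bonds at C19' and C23', and C24'–C25'.
2. Enabling feature: C16'–C17' is an ethylene bridge homoallylic to the C14'=C15' olefin, so it can be carried as the terminal vinyl group of a 3-methyl-1,3-diene that 9-BBN hydroborates only at C17'. C18' bears only hydrogen, so it can be the iodinated end of an (E)-2-methylalk-1-enyl iodide made from a terminal alkyne. Ring B is held as the hydroquinone dimethyl ether, which tolerates Grignard, borane and palladium chemistry.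
3. Forward order: the tail half (C18'–C32') is built by two rounds of alkyne methylalumination/iodination with one homopropargylzinc coupling between them. The head half (rings A and B plus C1'–C17') is built by allylation of an aryl Grignard reagent, terminal allylic oxidation and methylenation.
4. The halves are joined in one flask by diene hydroboration and B-alkyl Suzuki–Miyaura coupling; oxidation of ring B to the quinone ends the route.
5. Stereochemistry: the only stereocentre, C27' (R), is bought as (S)-citronellyl bromide and never sits next to a reacting carbon. The C2', C6' and C10' olefins come from (2E,6E,10E)-geranylgeraniol, C14' from E-selective selenium dioxide oxidation, and C18' and C22' from syn methylalumination followed by stereoretentive couplings.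

Key step: step 12

Remark: the (R) centre of the target has the spatial arrangement of the (S)-citronellol series (only the CIP priorities change on chain extension); (S)-citronellyl bromide, (2E,6E,10E)-geranylgeraniol, menadione and the two silyl alkynes are taken as commercial, isomerically pure materials.

Step 1
Reactants: 1 (S)-citronellyl bromide [(6S)-8-bromo-2,6-dimethyloct-2-ene]; 2 1-(trimethylsilyl)propyne
Product: 5 (R)-6,10-dimethylundec-9-en-1-yne, via lithiated silylpropyne 3 (not isolated), via silylated alkyne 4 (not isolated)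
Conditions: 2, n-BuLi, THF, −78 to −20 °C; 1, DMPU, −78 °C to rt; then MeOH, K2CO3, rt
Reagents that add atoms: none
Why: Propargylic lithiation of 2 gives an anion that should alkylate the unhindered primary bromide at its CH2 terminus (the silyl group blocks the allenyl terminus) in an SN2 propargylation, and base-catalysed methanolysis then removes the alkynyl silane, the stereocentre lying two carbons from the reacting carbon and staying untouched.

Step 2
Reactants: 5 (R)-6,10-dimethylundec-9-en-1-yne
Product: 7 (1E,6R)-1-iodo-2,6,10-trimethylundeca-1,9-diene, via alkenyldimethylalane 6 (not isolated)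
Conditions: AlMe3 (2 equiv), Cp2ZrCl2 (0.25 equiv), CH2Cl2, 0 °C to rt; then I2, THF, −30 to 0 °C
Reagents that add atoms: trimethylaluminium, C[Al](C)C; iodine, II
Why: Zirconium-catalysed syn methylalumination of the terminal alkyne (Negishi carboalumination) places methyl on the internal and aluminium on the terminal carbon, and iodinolysis of the C–Al bond with retention should give the E iodide while the isolated trisubstituted olefin stays inert.

Step 3
Reactants: 7 (1E,6R)-1-iodo-2,6,10-trimethylundeca-1,9-diene; 8 (4-bromobut-1-yn-1-yl)trimethylsilane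
Product: 10 trimethyl[(5E,10R)-6,10,14-trimethylpentadeca-5,13-dien-1-yn-1-yl]silane, via homopropargylzinc bromide 9 (not isolated)
Conditions: 8, Zn dust, I2 (5 mol%), DMA, 80 °C; then 7, PdCl2(DPEphos) (3 mol%), THF/DMA, rt
Reagents that add atoms: none
Why: In this Negishi alkyl–alkenyl coupling, oxidative addition of zerovalent palladium to the alkenyl iodide, transmetalation from the primary alkylzinc and reductive elimination all proceed with retention of the E geometry, and the wide-bite-angle diphosphine should outpace beta-hydride elimination.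

Step 4
Reactants: 10 trimethyl[(5E,10R)-6,10,14-trimethylpentadeca-5,13-dien-1-yn-1-yl]silane
Product: 11 (5E,10R)-6,10,14-trimethylpentadeca-5,13-dien-1-yne
Conditions: K2CO3, MeOH/THF, rt
Reagents that add atoms: none
Why: Base-catalysed methanolysis cleaves only the alkynyl C–Si bond and touches neither olefin nor the stereocentre.

Step 5
Reactants: 11 (5E,10R)-6,10,14-trimethylpentadeca-5,13-dien-1-yne
Product: 13 (1E,5E,10R)-1-iodo-2,6,10,14-tetramethylpentadeca-1,5,13-triene, via alkenyldimethylalane 12 (not isolated)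
Conditions: AlMe3 (2 equiv), Cp2ZrCl2 (0.25 equiv), CH2Cl2, 0 °C to rt; then I2, THF, −30 to 0 °C
Reagents that add atoms: trimethylaluminium, C[Al](C)C; iodine, II
Why: A second Negishi carboalumination adds Me–Al syn across the terminal alkyne of the 1,5-enyne and stereoretentive iodinolysis should fix the E geometry of the future C18'=C19' olefin, the two trisubstituted olefins being too hindered to carbometalate.

Step 6
Reactants: 14 menadione (2-methylnaphthalene-1,4-dione)
Product: 16 1,4-dimethoxy-2-methylnaphthalene, via menadiol 15 (not isolated)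
Conditions: Na2S2O4, n-Bu4NBr (cat.), THF/H2O, rt; then aq. KOH, Me2SO4, rt, under N2
Reagents that add atoms: dimethyl sulfate, COS(=O)(=O)OC
Why: Dithionite reduces the quinone to the hydroquinone, whose bis-phenoxide is O-methylated in the same flask (reductive methylation, Williamson-type etherification).

Step 7
Reactants: 16 1,4-dimethoxy-2-methylnaphthalene
Product: 17 2-bromo-1,4-dimethoxy-3-methylnaphthalene
Conditions: Br2, CH2Cl2, 0 °C
Reagents that add atoms: bromine, BrBr
Why: Electrophilic aromatic bromination should go to C-3, the only free position of the doubly methoxy-activated ring B.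

Step 8
Reactants: 18 (2E,6E,10E)-geranylgeraniol
Product: 19 (2E,6E,10E)-geranylgeranyl bromide
Conditions: PBr3, Et2O, −10 to 0 °C; used crude
Reagents that add atoms: phosphorus tribromide, BrP(Br)Br
Why: Bromide displaces the phosphite-activated primary allylic alcohol by SN2 at low temperature, which keeps the E geometry of the C2 olefin.

Step 9
Reactants: 17 2-bromo-1,4-dimethoxy-3-methylnaphthalene; 19 (2E,6E,10E)-geranylgeranyl bromide
Product: 21 2-[(2E,6E,10E)-3,7,11,15-tetramethylhexadeca-2,6,10,14-tetraen-1-yl]-1,4-dimethoxy-3-methylnaphthalene, via arylmagnesium bromide 20 (not isolated)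
Conditions: 17, Mg turnings, THF, reflux; then 19, CuBr·SMe2 (5 mol%), THF, −20 °C to rt
Reagents that add atoms: none
Why: Copper-catalysed allylation of the aryl Grignard reagent should occur by SN2 at the primary carbon, because the fully substituted gamma carbon blocks SN2' attack, so the C2'=C3' E geometry is carried over.

Step 10
Reactants: 21 2-[(2E,6E,10E)-3,7,11,15-tetramethylhexadeca-2,6,10,14-tetraen-1-yl]-1,4-dimethoxy-3-methylnaphthalene
Product: 23 (2E,6E,10E,14E)-16-(1,4-dimethoxy-3-methylnaphthalen-2-yl)-2,6,10,14-tetramethylhexadeca-2,6,10,14-tetraenal, via allylic alcohol 22 (not isolated)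
Conditions: SeO2 (0.3 equiv), t-BuOOH (3 equiv), salicylic acid (0.1 equiv), CH2Cl2, 0 °C to rt, run to partial conversion; filtered crude, MnO2, CH2Cl2, rt
Reagents that add atoms: selenium dioxide, O=[Se]=O; tert-butyl hydroperoxide, CC(C)(C)OO
Why: Riley-type allylic oxidation (ene reaction then [2,3] shift) should prefer the least hindered terminal isopropylidene group and oxidise its E methyl group, and MnO2 then converges the allylic alcohol/aldehyde mixture on the E enal without touching the isolated olefins or the aryl ethers.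

Step 11
Reactants: 23 (2E,6E,10E,14E)-16-(1,4-dimethoxy-3-methylnaphthalen-2-yl)-2,6,10,14-tetramethylhexadeca-2,6,10,14-tetraenal
Product: 24 2-[(2E,6E,10E,14E)-3,7,11,15-tetramethylheptadeca-2,6,10,14,16-pentaen-1-yl]-1,4-dimethoxy-3-methylnaphthalene
Conditions: Ph3PCH3Br, KOtBu, THF, 0 °C; then 23, 0 °C to rt
Reagents that add atoms: methyltriphenylphosphonium bromide, C[P+](c1ccccc1)(c1ccccc1)c1ccccc1.[Br-]
Why: Wittig methylenation with the non-stabilised ylide adds 1,2 to the enal and should give the terminal 3-methyl-1,3-diene with the C14'=C15' E geometry unchanged.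

Step 12
Reactants: 24 2-[(2E,6E,10E,14E)-3,7,11,15-tetramethylheptadeca-2,6,10,14,16-pentaen-1-yl]-1,4-dimethoxy-3-methylnaphthalene; 13 (1E,5E,10R)-1-iodo-2,6,10,14-tetramethylpentadeca-1,5,13-triene
Product: 26 1,4-dimethoxy-2-methyl-3-[(2E,6E,10E,14E,18E,22E,27R)-3,7,11,15,19,23,27,31-octamethyldotriaconta-2,6,10,14,18,22,30-heptaen-1-yl]naphthalene, via B-alkyl-9-BBN 25 (not isolated)
Conditions: 24, 9-BBN dimer (0.55 equiv), THF, 0 °C to rt; then 13, Pd(dppf)Cl2·CH2Cl2 (5 mol%), AsPh3 (5 mol%), 3 M aq. K3PO4, DMF, rt, degassed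
Reagents that add atoms: none
Why: 9-BBN should add in anti-Markovnikov fashion to the only monosubstituted olefin of 24, the terminal vinyl group C16'=C17' of the 3-methyl-1,3-diene, to give the primary homoallylic borane 25 with boron on C17', the four trisubstituted olefins being too hindered for this bulky dialkylborane. Aqueous K3PO4 then converts 25 into its hydroxyborate, zerovalent palladium inserts into the C(sp2)–I bond of 13 with retention, the primary alkyl group passes from boron to palladium, and reductive elimination forms the C17'–C18' bond. The closest known reaction type is the B-alkyl Suzuki–Miyaura coupling of 9-BBN adducts of terminal 1,3-dienes with (E)-2-methylalk-1-enyl iodides, as used to assemble polyprenoid chains. No ring is closed and no stereocentre is formed; the E configuration of the new C18'=C19' olefin is inherited from 13, where the syn methylalumination of step 5 fixed it. The selectivities needed are site selectivity in the hydroboration, secured by the steric contrast between CH2=CH and the trisubstituted olefins and by one equivalent of 9-BBN, and suppression of beta-hydride elimination from the alkylpalladium species, secured by the wide-bite-angle dppf ligand and the AsPh3 co-ligand, which speed transmetalation and reductive elimination. The aryl methyl ethers, the isopropylidene terminus and the remote C27' stereocentre take no part.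

Step 13
Reactants: 26 1,4-dimethoxy-2-methyl-3-[(2E,6E,10E,14E,18E,22E,27R)-3,7,11,15,19,23,27,31-octamethyldotriaconta-2,6,10,14,18,22,30-heptaen-1-yl]naphthalene
Product: 27 2-methyl-3-[(2E,6E,10E,14E,18E,22E,27R)-3,7,11,15,19,23,27,31-octamethyldotriaconta-2,6,10,14,18,22,30-heptaen-1-yl]naphthalene-1,4-dione
Conditions: (NH4)2Ce(NO3)6 (2.5 equiv), MeCN/CH2Cl2/H2O, 0 °C
Reagents that add atoms: water, O
Why: One-electron oxidation of the electron-rich ring B by tetravalent cerium gives the arene radical cation, which takes up water at the two ipso carbons and loses methanol to give the quinone (oxidative demethylation), a process that should be much faster than any attack on the isolated trisubstituted olefins and leaves C27' untouched.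

**Compound list**

1 | (S)-citronellyl bromide, (6S)-8-bromo-2,6-dimethyloct-2-ene | CC(C)=CCC[C@H](C)CCBr | starting material
2 | 1-(trimethylsilyl)propyne | CC#C[Si](C)(C)C | starting material
3 | 3-lithio-1-(trimethylsilyl)propyne | [Li]CC#C[Si](C)(C)C | intermediate
4 | trimethyl[(6R)-6,10-dimethylundec-9-en-1-yn-1-yl]silane | CC(C)=CCC[C@H](C)CCCC#C[Si](C)(C)C | intermediate
5 | (R)-6,10-dimethylundec-9-en-1-yne | CC(C)=CCC[C@H](C)CCCC#C | intermediate
6 | dimethyl[(1E,6R)-2,6,10-trimethylundeca-1,9-dien-1-yl]alane | CC(C)=CCC[C@H](C)CCC/C(C)=C/[Al](C)C | intermediate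
7 | (1E,6R)-1-iodo-2,6,10-trimethylundeca-1,9-diene | CC(C)=CCC[C@H](C)CCC/C(C)=C/I | intermediate
8 | (4-bromobut-1-yn-1-yl)trimethylsilane | BrCCC#C[Si](C)(C)C | starting material
9 | [4-(trimethylsilyl)but-3-yn-1-yl]zinc bromide | Br[Zn]CCC#C[Si](C)(C)C | intermediate
10 | trimethyl[(5E,10R)-6,10,14-trimethylpentadeca-5,13-dien-1-yn-1-yl]silane | CC(C)=CCC[C@H](C)CCC/C(C)=C/CCC#C[Si](C)(C)C | intermediate
11 | (5E,10R)-6,10,14-trimethylpentadeca-5,13-dien-1-yne | CC(C)=CCC[C@H](C)CCC/C(C)=C/CCC#C | intermediate
12 | dimethyl[(1E,5E,10R)-2,6,10,14-tetramethylpentadeca-1,5,13-trien-1-yl]alane | CC(C)=CCC[C@H](C)CCC/C(C)=C/CC/C(C)=C/[Al](C)C | intermediate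
13 | (1E,5E,10R)-1-iodo-2,6,10,14-tetramethylpentadeca-1,5,13-triene | CC(C)=CCC[C@H](C)CCC/C(C)=C/CC/C(C)=C/I | intermediate
14 | menadione, 2-methylnaphthalene-1,4-dione | CC1=CC(=O)c2ccccc2C1=O | starting material
15 | menadiol, 2-methylnaphthalene-1,4-diol | Cc1cc(O)c2ccccc2c1O | intermediate
16 | 1,4-dimethoxy-2-methylnaphthalene | COc1cc(C)c(OC)c2ccccc12 | intermediate
17 | 2-bromo-1,4-dimethoxy-3-methylnaphthalene | COc1c(Br)c(C)c(OC)c2ccccc12 | intermediate
18 | (2E,6E,10E)-geranylgeraniol | CC(C)=CCC/C(C)=C/CC/C(C)=C/CC/C(C)=C/CO | starting material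
19 | (2E,6E,10E)-geranylgeranyl bromide | CC(C)=CCC/C(C)=C/CC/C(C)=C/CC/C(C)=C/CBr | intermediate
20 | (1,4-dimethoxy-3-methylnaphthalen-2-yl)magnesium bromide | COc1c([Mg]Br)c(C)c(OC)c2ccccc12 | intermediate
21 | 2-[(2E,6E,10E)-3,7,11,15-tetramethylhexadeca-2,6,10,14-tetraen-1-yl]-1,4-dimethoxy-3-methylnaphthalene | CC(C)=CCC/C(C)=C/CC/C(C)=C/CC/C(C)=C/Cc1c(C)c(OC)c2ccccc2c1OC | intermediate
22 | (2E,6E,10E,14E)-16-(1,4-dimethoxy-3-methylnaphthalen-2-yl)-2,6,10,14-tetramethylhexadeca-2,6,10,14-tetraen-1-ol | OC/C(C)=C/CC/C(C)=C/CC/C(C)=C/CC/C(C)=C/Cc1c(C)c(OC)c2ccccc2c1OC | intermediate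
23 | (2E,6E,10E,14E)-16-(1,4-dimethoxy-3-methylnaphthalen-2-yl)-2,6,10,14-tetramethylhexadeca-2,6,10,14-tetraenal | O=C/C(C)=C/CC/C(C)=C/CC/C(C)=C/CC/C(C)=C/Cc1c(C)c(OC)c2ccccc2c1OC | intermediate
24 | 2-[(2E,6E,10E,14E)-3,7,11,15-tetramethylheptadeca-2,6,10,14,16-pentaen-1-yl]-1,4-dimethoxy-3-methylnaphthalene | C=C/C(C)=C/CC/C(C)=C/CC/C(C)=C/CC/C(C)=C/Cc1c(C)c(OC)c2ccccc2c1OC | intermediate
25 | 9-[(3E,7E,11E,15E)-17-(1,4-dimethoxy-3-methylnaphthalen-2-yl)-3,7,11,15-tetramethylheptadeca-3,7,11,15-tetraen-1-yl]-9-borabicyclo[3.3.1]nonane | C(C/C(C)=C/CC/C(C)=C/CC/C(C)=C/CC/C(C)=C/Cc1c(C)c(OC)c2ccccc2c1OC)B1C2CCCC1CCC2 | intermediate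
26 | 1,4-dimethoxy-2-methyl-3-[(2E,6E,10E,14E,18E,22E,27R)-3,7,11,15,19,23,27,31-octamethyldotriaconta-2,6,10,14,18,22,30-heptaen-1-yl]naphthalene | CC(C)=CCC[C@H](C)CCC/C(C)=C/CC/C(C)=C/CC/C(C)=C/CC/C(C)=C/CC/C(C)=C/CC/C(C)=C/Cc1c(C)c(OC)c2ccccc2c1OC | intermediate
27 | 2-methyl-3-[(2E,6E,10E,14E,18E,22E,27R)-3,7,11,15,19,23,27,31-octamethyldotriaconta-2,6,10,14,18,22,30-heptaen-1-yl]naphthalene-1,4-dione (CNP0319612.1) | CC(C)=CCC[C@H](C)CCC/C(C)=C/CC/C(C)=C/CC/C(C)=C/CC/C(C)=C/CC/C(C)=C/CC/C(C)=C/CC1=C(C)C(=O)c2ccccc2C1=O | target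

**Count and risks**

Total step count: 13. Longest linear sequence: 7 steps (steps 1, 2, 3, 4, 5, 12, 13 from 1; equally steps 6, 7, 9, 10, 11, 12, 13 from 14).

Steps most likely to fail:

1. Step 10. The allylic oxidation may not discriminate well enough between the terminal isopropylidene group and the three internal trisubstituted olefins, and it may over-oxidise. The fallback sets out from 21 and comes back at 23, and it replaces allylic oxidation by cleavage and re-olefination. Terminal-selective bromohydrin formation on 21 (NBS, THF/H2O, 0 °C) should give the racemic terminal bromohydrin F1. K2CO3 in MeOH closes it to the racemic terminal epoxide F2. HIO4 in THF/H2O cleaves the epoxide to the trisnor aldehyde F3. Wittig olefination of F3 with the stabilised ylide 2-(triphenylphosphoranylidene)propanal (toluene, 90 °C) should then give the E enal 23.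

2. Step 12. Hydroboration of the conjugated diene may be incomplete or may also touch the internal olefins, and slow alkyl transfer from boron may leave the alkenyl iodide to be reduced or homocoupled. The fallback sets out from 24 and comes back at 26, and it uses an isolated alkyl iodide and an alkylzinc in a Negishi coupling. Hydroboration of 24 with 9-BBN (via 25) and oxidation with NaOH/H2O2 should give the homoallylic alcohol F4, which can be purified. I2, PPh3 and imidazole in CH2Cl2 convert it into the homoallylic iodide F5. Iodine–lithium exchange (t-BuLi, 2 equiv, Et2O, −78 °C) gives the alkyllithium F6, and ZnBr2 in THF turns this into the alkylzinc bromide F7. Coupling of F7 with 13 (PdCl2(DPEphos), THF, rt) should give 26.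

3. Step 9. The allylation may suffer from partial E/Z scrambling at C2'=C3', from SN2' attack, or from Wurtz-type homocoupling of the allylic bromide. The fallback sets out from 19 (and 14) and comes back at 21, and it replaces the Grignard reaction by Lewis acid mediated allylation of the quinone. Bromide 19 and Bu3SnLi (THF, −78 °C) should give the geranylgeranyl tributylstannane F8. F8 and menadione 14 with BF3·OEt2 (CH2Cl2, −78 °C) should give, after carbonyl addition and allyl shift to C-3, the menaquinol-4 F9, which Ag2O oxidises at work-up to the menaquinone-4 F10. Reductive methylation of F10 under the conditions of step 6 (through F9 again) should give 21.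

**Further compounds**

F1 | step 10 | racemic (6E,10E,14E)-3-bromo-16-(1,4-dimethoxy-3-methylnaphthalen-2-yl)-2,6,10,14-tetramethylhexadeca-6,10,14-trien-2-ol | CC(C)(O)C(Br)CC/C(C)=C/CC/C(C)=C/CC/C(C)=C/Cc1c(C)c(OC)c2ccccc2c1OC
F2 | step 10 | racemic 2-[(2E,6E,10E)-13-(3,3-dimethyloxiran-2-yl)-3,7,11-trimethyltrideca-2,6,10-trien-1-yl]-1,4-dimethoxy-3-methylnaphthalene | CC1(C)OC1CC/C(C)=C/CC/C(C)=C/CC/C(C)=C/Cc1c(C)c(OC)c2ccccc2c1OC
F3 | step 10 | (4E,8E,12E)-14-(1,4-dimethoxy-3-methylnaphthalen-2-yl)-4,8,12-trimethyltetradeca-4,8,12-trienal | O=CCC/C(C)=C/CC/C(C)=C/CC/C(C)=C/Cc1c(C)c(OC)c2ccccc2c1OC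
F4 | step 12 | (3E,7E,11E,15E)-17-(1,4-dimethoxy-3-methylnaphthalen-2-yl)-3,7,11,15-tetramethylheptadeca-3,7,11,15-tetraen-1-ol | OCC/C(C)=C/CC/C(C)=C/CC/C(C)=C/CC/C(C)=C/Cc1c(C)c(OC)c2ccccc2c1OC
F5 | step 12 | 2-[(2E,6E,10E,14E)-17-iodo-3,7,11,15-tetramethylheptadeca-2,6,10,14-tetraen-1-yl]-1,4-dimethoxy-3-methylnaphthalene | ICC/C(C)=C/CC/C(C)=C/CC/C(C)=C/CC/C(C)=C/Cc1c(C)c(OC)c2ccccc2c1OC
F6 | step 12 | [(3E,7E,11E,15E)-17-(1,4-dimethoxy-3-methylnaphthalen-2-yl)-3,7,11,15-tetramethylheptadeca-3,7,11,15-tetraen-1-yl]lithium | [Li]CC/C(C)=C/CC/C(C)=C/CC/C(C)=C/CC/C(C)=C/Cc1c(C)c(OC)c2ccccc2c1OC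
F7 | step 12 | [(3E,7E,11E,15E)-17-(1,4-dimethoxy-3-methylnaphthalen-2-yl)-3,7,11,15-tetramethylheptadeca-3,7,11,15-tetraen-1-yl]zinc bromide | Br[Zn]CC/C(C)=C/CC/C(C)=C/CC/C(C)=C/CC/C(C)=C/Cc1c(C)c(OC)c2ccccc2c1OC
F8 | step 9 | tributyl[(2E,6E,10E)-3,7,11,15-tetramethylhexadeca-2,6,10,14-tetraen-1-yl]stannane | CC(C)=CCC/C(C)=C/CC/C(C)=C/CC/C(C)=C/C[Sn](CCCC)(CCCC)CCCC
F9 | step 9 | menaquinol-4, 2-methyl-3-[(2E,6E,10E)-3,7,11,15-tetramethylhexadeca-2,6,10,14-tetraen-1-yl]naphthalene-1,4-diol | CC(C)=CCC/C(C)=C/CC/C(C)=C/CC/C(C)=C/Cc1c(C)c(O)c2ccccc2c1O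
F10 | step 9 | menaquinone-4, 2-methyl-3-[(2E,6E,10E)-3,7,11,15-tetramethylhexadeca-2,6,10,14-tetraen-1-yl]naphthalene-1,4-dione | CC(C)=CCC/C(C)=C/CC/C(C)=C/CC/C(C)=C/CC1=C(C)C(=O)c2ccccc2C1=O
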